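## Structural features

Compound 22 is an isoflavone: a benzene ring (ring A) fused to a 4-pyranone (ring C), with a second benzene (ring B) attached through the single bond C3–C1'. Ring A carries one free phenol at C7. Ring B is 1,2,4,5-tetrasubstituted, with a free phenol at C2', a methyl ether at C4' and a 3-methylbut-2-enyl (prenyl) chain at C5', para to the C2' hydroxyl and ortho to the methoxy group. There is no stereocentre, so none stand next to each other; the only geometric element on the way is the enol double bond of the C2–C3 unit before ring C closes. The fragile parts are the trisubstituted prenyl alkene (acid, electrophilic halogen, hydrogenation), the two phenols and C2 of the pyranone, a vinylogous ester carbon open to hard nucleophiles. The real difficulty is to join ring B at C3 with its three substituents in fixed positions and to build rings A and C without the strongly acidic acylations of classical deoxybenzoin chemistry, which the prenyl group would not survive. The key step uses the fact that O1–C8a and C4–C4a start from the adjacent ring A carbons C8a and C4a: ring A can enter as an aryne whose two carbons accept the enol oxygen and the ester carbon of an O1–C2=C3–C4 unit already carrying ring B at C3. Because ring A is unsymmetrical (oxygen at C7), a bromine at C5, next to C4a, orients the addition and is removed afterwards.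

## Logic of the disconnections

**22 to 21.** The two O–CH2 acetal bonds at O7 and O2' are cut. Both phenols must stay masked through the organometallic, basic and aryne steps. The forward step must be an acidic acetal cleavage mild enough to leave the prenyl alkene alone; the prenyl group sits beside a methyl ether and a hydrogen, so no chroman can form.

**21 to 20.** The C5–H bond is replaced by C5–Br. The bromine is a traceless control element for the aryne step. The forward step must reduce an aryl bromide without touching the alkene, the pyranone double bond or the acetals.

**20 to 17 and 7 (through 18 and 19).** O1–C8a and C4–C4a are cut, dividing the molecule into ring A (7) and the C2–C3–C4 unit with ring B (17). One operation makes both inter-fragment bonds and ring C. The forward step must be regioselective on the aryne, go through oxygen and not carbon of the enolate, and place the new aryl ether cis to the ester. In 7 the silyl group is remote from bromine, so the anion that fluoride creates can only expel triflate.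

**17 to 15 and 16.** The C2–C3 bond is cut; a crossed Claisen condensation makes it. The formyl donor 16 cannot enolise and shares the methoxide of the ester, so no scrambling arises.

**15 to 14 to 13 to 11.** The ester O–CH3 bond, then the carboxyl oxygens, then the bond between the benzylic carbon and the carboxyl carbon are cut. This is a one-carbon homologation of an aldehyde, and it must run under basic conditions to spare the acetal and the alkene.

**11 to 9 and 10.** The aryl–CH2 bond at C5' is cut. The forward cross-coupling must deliver the linear (α) prenyl isomer and tolerate the aldehyde.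

**9 to 8.** The O–CH2 acetal bond at the salicyl oxygen is cut; protection must come before any palladium or strong-base chemistry.

**7 to 4 (through 5 and 6).** The C–Si and O–S bonds are cut and one C–Br is regenerated. The forward one-pot sequence must exchange exactly one of the two bromines so that the other remains as the directing group.

**4 to 3.** The two C–Br bonds ortho to the free hydroxyl are cut; bromination must avoid HBr, which would cleave the acetal.

**3 to 2 to 1.** This is a protecting-group exchange on the hydroquinone: benzyl is removed and the acetal stays on the oxygen that becomes O7.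

## Other disconnections considered

**Alternative 1:** The cut removes ring B altogether (C2'–C3', C4'–C5' and C1'–C2'), leading back to the dienyl diazoketone A2 and methoxyacetylene A3.
- **Forward step:** irradiation of A2 should cause a Wolff rearrangement with migration of the chromonylvinyl group, giving a vinylketene with the prenyl chain on its α-carbon. [2+2] addition of A3, four-electron opening of the cyclobutenone, six-electron closure and tautomerisation would give A1 with the C2' hydroxyl free; fluoride desilylation would then give 22.
- **In favour:** the pericyclic cascade fixes the ring B pattern by mechanism (methoxy meta, prenyl para and ring C ortho to the new hydroxyl). The reaction type has precedent, no directing atom has to be removed, and the endgame is one non-acidic deprotection. On regiocontrol and on the mildness of the last step it is the better plan.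
- **Against:** A2 is a diazo compound that must be built on a 3-vinylchromone, with diazo transfer to an α-branched ketone. The chromone and enone chromophores absorb where the diazoketone does, so E/Z isomerisation and photocycloaddition at C2=C3 may compete. The carbene may be intercepted by the prenyl alkene, and A3 is volatile and unstable.
- **Comparison:** structurally it is less convergent, because all of ring B is carried in one linear chain on ring C, whereas the chosen plan joins two aromatic halves. Mechanistically it rests on a known cascade where the chosen plan rests on an untested one, a point for the alternative, though it adds photochemical and diazo hazards. Step economy should be about equal, since the steps saved at the end are spent on A2.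

**Alternative 2:** The cut is the C3–C1' bond, made while ring B is tied to C2 through a carboxylate bridge.
- **Forward step:** ester A5, from acid A7 and phenol A6, would undergo palladium-catalysed intramolecular direct arylation (oxidative addition at C3–Br, concerted metalation–deprotonation of the ortho C–H para to the methoxy group) to give lactone A4. Lactone opening, decarboxylation at C2 and acetal removal would follow.
- **In favour:** the C2' oxygen arrives as part of the tether and needs no protecting group. The tether makes the arylation intramolecular and sends it to the less hindered ortho position, which is the correct one. Direct arylation of aryl esters of ortho-halo acids to six-membered lactones is a known reaction type. The sequence is convergent and probably one or two steps shorter. On precedent and step count it is equal or better.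
- **Against:** the aryl ester of an electron-poor chromone acid is labile towards the carbonate or carboxylate base at the temperatures direct arylation needs. Saponifying the lactone exposes the base-sensitive pyranone to hydroxide. Decarboxylating a chromone-2-carboxylic acid needs strong heating, during which the free C2' phenol can re-close onto C2 or the carboxyl group.
- **Comparison:** both plans use a traceless auxiliary; the bromine of the chosen plan leaves under mild reductive conditions, whereas the carboxyl bridge leaves only under forcing ones, so the exit of the chosen plan is safer. The bond-forming step of the alternative is the better precedented.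

**Alternative 3:** The cut is O1–C8a alone, formed by nucleophilic aromatic substitution.
- **Forward step:** formylation of deoxybenzoin A10 would give keto aldehyde A9, whose enolate oxygen displaces the ortho fluorine to close ring C and give A8. The remaining C7 fluorine would then be exchanged for oxygen with a hydroxide surrogate, and the acetal removed.
- **In favour:** it forms the same O1–C8a bond as the chosen plan by textbook addition–elimination. Only the ortho fluorine can be reached, the enolate carbon cannot cyclise, and enolate geometry is irrelevant because C4 is already bonded to ring A. The ring closure is therefore more secure than the chosen key step, and the route to A8 is short (A10 could come from 14), so in certainty of ring formation and step count it is equal or better.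
- **Against:** the difficulty moves to the end. Replacing fluorine by hydroxyl at C7 of a chromone needs an oxygen nucleophile that can also attack C2 and open ring C. A benzyl-type surrogate would need a deprotection the prenyl group does not tolerate, and forcing conditions endanger the C2' acetal.
- **Comparison:** the chosen plan carries the C7 oxygen from the first step and ends with a reliable hydrodebromination, so its exit is better; its key step is the less certain of the two.

Key step: step 11

Remark on the chemistry: 17 is written as the Z enol (hydroxyl cis to the ester). It equilibrates with the E enol and the formyl-ester tautomer, and all give the same delocalised enolate 18. Atom mapping was checked: the silicon-bearing carbon of 7 becomes C8a, the triflate-bearing carbon becomes C4a and bromine ends at C5; no structure needed correction. Compounds 1, 8, 10 and 16 are taken as purchasable.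

## Route

Step 1
Reactants: 1 4-(benzyloxy)phenol
Product: 2 1-(benzyloxy)-4-(methoxymethoxy)benzene
Conditions: MOMCl, i-Pr2NEt, CH2Cl2, 0 °C to rt
Reagents that add atoms: chloromethyl methyl ether, COCCl
Why: O-alkylation of the phenol by the reactive α-chloro ether (Williamson-type acetal formation); the benzyl ether is inert.

Step 2
Reactants: 2 1-(benzyloxy)-4-(methoxymethoxy)benzene
Product: 3 4-(methoxymethoxy)phenol
Conditions: H2 (1 atm), 10% Pd/C, EtOAc, rt
Reagents that add atoms: none
Why: Hydrogenolysis of the benzyl aryl ether under neutral conditions; the acetal is not cleaved by hydrogen over palladium.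

Step 3
Reactants: 3 4-(methoxymethoxy)phenol
Product: 4 2,6-dibromo-4-(methoxymethoxy)phenol
Conditions: NBS (2.05 equiv), i-Pr2NH (0.1 equiv), CH2Cl2, 0 °C to rt
Reagents that add atoms: N-bromosuccinimide, O=C1CCC(=O)N1Br
Why: Amine-mediated electrophilic aromatic bromination, directed to both positions ortho to the free hydroxyl because para is blocked and the hydroxyl activates more strongly than the acetal oxygen; no HBr is formed, so the acetal survives.

Step 4
Reactants: 4 2,6-dibromo-4-(methoxymethoxy)phenol
Product: 7 2-bromo-4-(methoxymethoxy)-6-(trimethylsilyl)phenyl trifluoromethanesulfonate, via trimethylsilyl ether 5 (not isolated), via lithium phenoxide 6 (not isolated)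
Conditions: (Me3Si)2NH, THF, 65 °C, then evaporation; n-BuLi (1.05 equiv), THF, −78 °C; Tf2O, −78 °C to rt
Reagents that add atoms: hexamethyldisilazane, C[Si](C)(C)N[Si](C)(C)C; trifluoromethanesulfonic anhydride, O=S(=O)(OS(=O)(=O)C(F)(F)F)C(F)(F)F
Why: O-silylation, bromine–lithium exchange at one of the two equivalent bromines, 1,3 oxygen-to-carbon silyl shift (retro-Brook rearrangement) driven by phenoxide formation, then O-triflation; this is the standard one-pot entry to ortho-silylaryl triflates carrying a halogen beside the triflate.

Step 5
Reactants: 8 5-bromo-2-hydroxy-4-methoxybenzaldehyde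
Product: 9 5-bromo-4-methoxy-2-(methoxymethoxy)benzaldehyde
Conditions: MOMCl, i-Pr2NEt, CH2Cl2, 0 °C to rt
Reagents that add atoms: chloromethyl methyl ether, COCCl
Why: O-alkylation of the salicyl phenol (acetal formation); the aldehyde and the aryl bromide do not react.

Step 6
Reactants: 9 5-bromo-4-methoxy-2-(methoxymethoxy)benzaldehyde; 10 4,4,5,5-tetramethyl-2-(3-methylbut-2-enyl)-1,3,2-dioxaborolane
Product: 11 4-methoxy-2-(methoxymethoxy)-5-(3-methylbut-2-enyl)benzaldehyde
Conditions: PdCl2(dppf)·CH2Cl2 (5 mol %), K3PO4, THF–H2O, 70 °C
Reagents that add atoms: none
Why: Suzuki–Miyaura coupling of an aryl bromide with an allylboronate; equilibration of the prenylpalladium intermediate to the less hindered primary σ-allyl form before reductive elimination should give the linear prenyl arene, and the aldehyde tolerates aqueous phosphate.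

Step 7
Reactants: 11 4-methoxy-2-(methoxymethoxy)-5-(3-methylbut-2-enyl)benzaldehyde
Product: 13 2-[4-methoxy-2-(methoxymethoxy)-5-(3-methylbut-2-enyl)phenyl]acetonitrile, via N-vinylformamide adduct 12 (not isolated)
Conditions: TosMIC, t-BuOK (2.5 equiv), DME, −40 °C; then MeOH, 65 °C
Reagents that add atoms: p-toluenesulfonylmethyl isocyanide, Cc1ccc(S(=O)(=O)C[N+]#[C-])cc1
Why: Van Leusen reductive cyanation: the isocyanide anion adds to the aldehyde, the oxazoline opens to the N-formyl enamide 12, and methanolysis removes the formyl group and sulfinate to leave the homologous nitrile; the all-basic medium spares acetal and alkene.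

Step 8
Reactants: 13 2-[4-methoxy-2-(methoxymethoxy)-5-(3-methylbut-2-enyl)phenyl]acetonitrile
Product: 14 2-[4-methoxy-2-(methoxymethoxy)-5-(3-methylbut-2-enyl)phenyl]acetic acid
Conditions: KOH, EtOH–H2O, reflux; then 1 M HCl to pH 4, 0 °C
Reagents that add atoms: water (delivered as hydroxide), O
Why: Base hydrolysis of the nitrile through the amide to the carboxylate; acetal and prenyl group are stable to hydroxide, and brief cold acidification to pH 4 does not cleave the acetal.

Step 9
Reactants: 14 2-[4-methoxy-2-(methoxymethoxy)-5-(3-methylbut-2-enyl)phenyl]acetic acid
Product: 15 methyl 2-[4-methoxy-2-(methoxymethoxy)-5-(3-methylbut-2-enyl)phenyl]acetate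
Conditions: MeI, K2CO3, DMF, rt
Reagents that add atoms: iodomethane, CI
Why: O-alkylation of the carboxylate (SN2); carbonate is too weak to deprotonate the benzylic position, so no C-methylation is expected.

Step 10
Reactants: 15 methyl 2-[4-methoxy-2-(methoxymethoxy)-5-(3-methylbut-2-enyl)phenyl]acetate; 16 methyl formate
Product: 17 methyl (Z)-3-hydroxy-2-[4-methoxy-2-(methoxymethoxy)-5-(3-methylbut-2-enyl)phenyl]prop-2-enoate
Conditions: NaH (2.5 equiv), HCO2Me (10 equiv), THF, 0 °C to rt; then AcOH, 0 °C
Reagents that add atoms: none
Why: Crossed Claisen condensation of the arylacetate enolate with a non-enolisable formate, driven by formation of the stabilised enolate; mild acid releases the hydrogen-bonded enol.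

Step 11
Reactants: 17 methyl (Z)-3-hydroxy-2-[4-methoxy-2-(methoxymethoxy)-5-(3-methylbut-2-enyl)phenyl]prop-2-enoate; 7 2-bromo-4-(methoxymethoxy)-6-(trimethylsilyl)phenyl trifluoromethanesulfonate
Product: 20 5-bromo-7-(methoxymethoxy)-3-[4-methoxy-2-(methoxymethoxy)-5-(3-methylbut-2-enyl)phenyl]chromen-4-one, via cesium enolate 18 (not isolated), via 3-bromo-5-(methoxymethoxy)benzyne 19 (not isolated)
Conditions: CsF (4 equiv), 7 (1.3 equiv), THF, 65 °C, sealed vessel
Reagents that add atoms: none
Why: Proposed new method: fluoride removes the silyl group of 7 and the aryl anion expels triflate to give aryne 19, while fluoride as base converts enol 17 into cesium enolate 18; the enolate oxygen should add to the aryne carbon meta to bromine, and the aryl anion created beside bromine should add to the ester carbonyl and expel methoxide, so that O1–C8a and C4–C4a form in one operation. The closest known reaction type is the CsF-mediated coupling of ortho-silylaryl triflates with methyl salicylates to xanthones, of which 18 is the open-chain vinylogue. Ring C closes by 6-exo-trig attack of the aryl carbanion on the ester carbon, possible only from the adduct in which the new aryloxy group and the ester are cis on C2=C3. No stereocentre is formed. Regioselectivity rests on the C–Br bond, which distorts 19 so that the remote aryne carbon is the flatter, more electrophilic terminus and the negative charge builds up beside the inductively withdrawing halogen; the C7 acetal oxygen is not adjacent to the triple bond and should exert only a weak, subordinate bias. Attack through oxygen and not carbon rests on the fully substituted enolate carbon, flanked by an ortho-alkoxyaryl group and the ester, against the unhindered terminal oxygen of a hard cesium enolate. THF is chosen over acetonitrile so that no acidic solvent C–H competes with acyl capture and so that cesium chelation between the two enolate oxygens favours the Z geometry needed for closure.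

Step 12
Reactants: 20 5-bromo-7-(methoxymethoxy)-3-[4-methoxy-2-(methoxymethoxy)-5-(3-methylbut-2-enyl)phenyl]chromen-4-one
Product: 21 7-(methoxymethoxy)-3-[4-methoxy-2-(methoxymethoxy)-5-(3-methylbut-2-enyl)phenyl]chromen-4-one
Conditions: Pd(PPh3)4 (5 mol %), HCO2H (3 equiv), Et3N (4 equiv), DMF, 80 °C
Reagents that add atoms: none
Why: Palladium-catalysed transfer hydrodehalogenation: zerovalent palladium inserts into the C5–Br bond (activated by the peri carbonyl), formate exchanges for bromide and decarboxylates to an arylpalladium hydride, and reductive elimination gives C5–H; excess amine keeps the medium non-acidic and the isolated trisubstituted alkene is not a substrate.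

Step 13
Reactants: 21 7-(methoxymethoxy)-3-[4-methoxy-2-(methoxymethoxy)-5-(3-methylbut-2-enyl)phenyl]chromen-4-one
Product: 22 7-hydroxy-3-[2-hydroxy-4-methoxy-5-(3-methylbut-2-enyl)phenyl]chromen-4-one
Conditions: 2 M aq HCl, MeOH–THF, 45 °C
Reagents that add atoms: none
Why: Acid-catalysed acetal exchange with methanol frees both phenols; the prenyl group has no free hydroxyl beside it, so acid-induced chroman formation has no pathway, and dilute acid at mild temperature should leave the alkene unchanged.

## Compound list

1 | 4-(benzyloxy)phenol | Oc1ccc(OCc2ccccc2)cc1 | starting material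
2 | 1-(benzyloxy)-4-(methoxymethoxy)benzene | COCOc1ccc(OCc2ccccc2)cc1 | intermediate
3 | 4-(methoxymethoxy)phenol | COCOc1ccc(O)cc1 | intermediate
4 | 2,6-dibromo-4-(methoxymethoxy)phenol | COCOc1cc(Br)c(O)c(Br)c1 | intermediate
5 | [2,6-dibromo-4-(methoxymethoxy)phenoxy]trimethylsilane | COCOc1cc(Br)c(O[Si](C)(C)C)c(Br)c1 | intermediate
6 | lithium 2-bromo-4-(methoxymethoxy)-6-(trimethylsilyl)phenoxide | COCOc1cc(Br)c([O-])c([Si](C)(C)C)c1.[Li+] | intermediate
7 | 2-bromo-4-(methoxymethoxy)-6-(trimethylsilyl)phenyl trifluoromethanesulfonate | COCOc1cc(Br)c(OS(=O)(=O)C(F)(F)F)c([Si](C)(C)C)c1 | intermediate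
8 | 5-bromo-2-hydroxy-4-methoxybenzaldehyde | COc1cc(O)c(C=O)cc1Br | starting material
9 | 5-bromo-4-methoxy-2-(methoxymethoxy)benzaldehyde | COCOc1cc(OC)c(Br)cc1C=O | intermediate
10 | 4,4,5,5-tetramethyl-2-(3-methylbut-2-enyl)-1,3,2-dioxaborolane | CC(C)=CCB1OC(C)(C)C(C)(C)O1 | starting material
11 | 4-methoxy-2-(methoxymethoxy)-5-(3-methylbut-2-enyl)benzaldehyde | COCOc1cc(OC)c(CC=C(C)C)cc1C=O | intermediate
12 | N-[2-[4-methoxy-2-(methoxymethoxy)-5-(3-methylbut-2-enyl)phenyl]-1-(4-methylphenyl)sulfonylethenyl]formamide (present as its potassium salt; alkene geometry not defined, either isomer reacts on) | O=CNC(=Cc1cc(CC=C(C)C)c(OC)cc1OCOC)S(=O)(=O)c1ccc(C)cc1 | intermediate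
13 | 2-[4-methoxy-2-(methoxymethoxy)-5-(3-methylbut-2-enyl)phenyl]acetonitrile | COCOc1cc(OC)c(CC=C(C)C)cc1CC#N | intermediate
14 | 2-[4-methoxy-2-(methoxymethoxy)-5-(3-methylbut-2-enyl)phenyl]acetic acid | COCOc1cc(OC)c(CC=C(C)C)cc1CC(=O)O | intermediate
15 | methyl 2-[4-methoxy-2-(methoxymethoxy)-5-(3-methylbut-2-enyl)phenyl]acetate | COCOc1cc(OC)c(CC=C(C)C)cc1CC(=O)OC | intermediate
16 | methyl formate | COC=O | starting material
17 | methyl (Z)-3-hydroxy-2-[4-methoxy-2-(methoxymethoxy)-5-(3-methylbut-2-enyl)phenyl]prop-2-enoate | COC(=O)/C(=C\O)c1cc(CC=C(C)C)c(OC)cc1OCOC | intermediate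
18 | cesium (Z)-3-methoxy-2-[4-methoxy-2-(methoxymethoxy)-5-(3-methylbut-2-enyl)phenyl]-3-oxoprop-1-en-1-olate | COC(=O)/C(=C\[O-])c1cc(CC=C(C)C)c(OC)cc1OCOC.[Cs+] | intermediate
19 | 3-bromo-5-(methoxymethoxy)benzyne | COCOC1=CC#CC(Br)=C1 | intermediate
20 | 5-bromo-7-(methoxymethoxy)-3-[4-methoxy-2-(methoxymethoxy)-5-(3-methylbut-2-enyl)phenyl]chromen-4-one | COCOc1cc(Br)c2c(c1)occ(-c1cc(CC=C(C)C)c(OC)cc1OCOC)c2=O | intermediate
21 | 7-(methoxymethoxy)-3-[4-methoxy-2-(methoxymethoxy)-5-(3-methylbut-2-enyl)phenyl]chromen-4-one | COCOc1ccc2c(c1)occ(-c1cc(CC=C(C)C)c(OC)cc1OCOC)c2=O | intermediate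
22 | 7-hydroxy-3-[2-hydroxy-4-methoxy-5-(3-methylbut-2-enyl)phenyl]chromen-4-one | COc1cc(O)c(-c2coc3cc(O)ccc3c2=O)cc1CC=C(C)C | target

## Step count and least certain steps

Total: 13 steps (steps 1–4 to 7; steps 5–10 to 17; step 11 joins them; steps 12 and 13 finish). Longest linear sequence: 9 steps (steps 5–13, from 8 to 22).

**Step 11 (key step, new method).**
- Several processes could divert it: attack of the aryne by the enolate carbon followed by formyl transfer to the aryl anion (σ-insertion); O-arylation from the E enolate geometry, after which the aryl anion cannot reach the ester and is protonated; loss of bromide from the ortho-bromoaryl anion before acyl capture, which regenerates an aryne; and ene reaction of the aryne with the prenyl group.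
- These are plausible because β-dicarbonyl enolates usually react with arynes at carbon, and because an aryl anion next to bromine has a good leaving group beside it.
- Fallback by known chemistry, from 14 to 22: amide coupling of 14 with N,O-dimethylhydroxylamine (EDC·HCl, HOBt, i-Pr2NEt) gives N-methoxy-N-methyl-2-[4-methoxy-2-(methoxymethoxy)-5-(3-methylbut-2-enyl)phenyl]acetamide F1. Commercial 4-bromoresorcinol is protected (MOMCl, i-Pr2NEt) to 1-bromo-2,4-bis(methoxymethoxy)benzene F2. Bromine–lithium exchange on F2 (n-BuLi, THF, −78 °C) and addition to F1 gives 1-[2,4-bis(methoxymethoxy)phenyl]-2-[4-methoxy-2-(methoxymethoxy)-5-(3-methylbut-2-enyl)phenyl]ethanone F3. Condensation with N,N-dimethylformamide dimethyl acetal (toluene, 90 °C) gives (E)-1-[2,4-bis(methoxymethoxy)phenyl]-3-(dimethylamino)-2-[4-methoxy-2-(methoxymethoxy)-5-(3-methylbut-2-enyl)phenyl]prop-2-en-1-one F4. Dilute HCl in methanol (45 °C) removes the three acetals, and the freed ortho phenol adds to the enaminone and expels dimethylamine, closing ring C and returning at 22.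

**Step 6.**
- Reductive elimination may occur from the tertiary σ-allyl palladium species before it equilibrates, giving the branched (1,1-dimethylallyl) isomer; protodeboronation of the allylboronate may also compete. The electron-rich, ortho-substituted bromide undergoes oxidative addition slowly, which gives these processes time.
- Fallback, from 9 back to 11: Suzuki–Miyaura allylation of 9 with 2-allyl-4,4,5,5-tetramethyl-1,3,2-dioxaborolane under the same catalyst gives 4-methoxy-2-(methoxymethoxy)-5-(prop-2-enyl)benzaldehyde F5, which has no regiochemical ambiguity. Cross-metathesis with excess 2-methylbut-2-ene (second-generation Grubbs catalyst, RuCl2(H2IMes)(PCy3)(=CHPh), CH2Cl2, 40 °C) then gives 11.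

**Step 7.**
- The oxazoline intermediate may eliminate sulfinate to an oxazole instead of ring-opening to 12, or addition to the hindered, electron-rich aldehyde may be incomplete.
- Fallback, from 11 to 14, bypassing 13: addition of trichloromethyl anion (CCl3CO2Na, CCl3CO2H, DMF, rt) gives racemic 2,2,2-trichloro-1-[4-methoxy-2-(methoxymethoxy)-5-(3-methylbut-2-enyl)phenyl]ethanol F6. Treatment with NaBH4 and NaOH in t-BuOH (55 °C) forms the gem-dichloroepoxide, opens it with hydride at the benzylic carbon and hydrolyses the acyl chloride, giving 14 (Jocic-type reductive homologation).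

**Step 13.**
- Markovnikov addition of HCl, water or methanol across the prenyl double bond may occur during the longer exposure needed to cleave the less reactive acetal.
- Fallback, from 21 to 22, with no new compound (F0): non-protic acetal transfer to a thiol, using ZnBr2 and propane-1-thiol in CH2Cl2 at 0 °C. This replaces Brønsted-acid solvolysis by Lewis-acid activation with a soft nucleophile, with no protic acid present to add to the alkene.

## Further compounds

F1 | step 11 | N-methoxy-N-methyl-2-[4-methoxy-2-(methoxymethoxy)-5-(3-methylbut-2-enyl)phenyl]acetamide | CON(C)C(=O)Cc1cc(CC=C(C)C)c(OC)cc1OCOC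
F2 | step 11 | 1-bromo-2,4-bis(methoxymethoxy)benzene | COCOc1ccc(Br)c(OCOC)c1
F3 | step 11 | 1-[2,4-bis(methoxymethoxy)phenyl]-2-[4-methoxy-2-(methoxymethoxy)-5-(3-methylbut-2-enyl)phenyl]ethanone | COCOc1ccc(C(=O)Cc2cc(CC=C(C)C)c(OC)cc2OCOC)c(OCOC)c1
F4 | step 11 | (E)-1-[2,4-bis(methoxymethoxy)phenyl]-3-(dimethylamino)-2-[4-methoxy-2-(methoxymethoxy)-5-(3-methylbut-2-enyl)phenyl]prop-2-en-1-one | CN(C)/C=C(\c1cc(CC=C(C)C)c(OC)cc1OCOC)C(=O)c1ccc(OCOC)cc1OCOC
F5 | step 6 | 4-methoxy-2-(methoxymethoxy)-5-(prop-2-enyl)benzaldehyde | COCOc1cc(OC)c(CC=C)cc1C=O
F6 | step 7 | 2,2,2-trichloro-1-[4-methoxy-2-(methoxymethoxy)-5-(3-methylbut-2-enyl)phenyl]ethanol (racemic) | COCOc1cc(OC)c(CC=C(C)C)cc1C(O)C(Cl)(Cl)Cl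
F0 | step 13 | none | none
A1 | alternative 1 | 3-[2-hydroxy-4-methoxy-5-(3-methylbut-2-enyl)phenyl]-7-(triisopropylsilyloxy)chromen-4-one | COc1cc(O)c(-c2coc3cc(O[Si](C(C)C)(C(C)C)C(C)C)ccc3c2=O)cc1CC=C(C)C
A2 | alternative 1 | (E)-4-diazo-7-methyl-1-[4-oxo-7-(triisopropylsilyloxy)chromen-3-yl]octa-1,6-dien-3-one | CC(C)=CCC(=[N+]=[N-])C(=O)/C=C/c1coc2cc(O[Si](C(C)C)(C(C)C)C(C)C)ccc2c1=O
A3 | alternative 1 | methoxyacetylene (methoxyethyne) | COC#C
A4 | alternative 2 | lactone of 3-[2-hydroxy-4-methoxy-5-(3-methylbut-2-enyl)phenyl]-7-(methoxymethoxy)-4-oxochromene-2-carboxylic acid (carbonyl bridge from C2 to the C2' oxygen) | COCOc1ccc2c(c1)oc1C(=O)Oc3cc(OC)c(CC=C(C)C)cc3-c1c2=O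
A5 | alternative 2 | 3-methoxy-4-(3-methylbut-2-enyl)phenyl 3-bromo-7-(methoxymethoxy)-4-oxochromene-2-carboxylate | COCOc1ccc2c(c1)oc(C(=O)Oc1ccc(CC=C(C)C)c(OC)c1)c(Br)c2=O
A6 | alternative 2 | 3-methoxy-4-(3-methylbut-2-enyl)phenol | COc1cc(O)ccc1CC=C(C)C
A7 | alternative 2 | 3-bromo-7-(methoxymethoxy)-4-oxochromene-2-carboxylic acid | COCOc1ccc2c(c1)oc(C(=O)O)c(Br)c2=O
A8 | alternative 3 | 7-fluoro-3-[4-methoxy-2-(methoxymethoxy)-5-(3-methylbut-2-enyl)phenyl]chromen-4-one | COCOc1cc(OC)c(CC=C(C)C)cc1-c1coc2cc(F)ccc2c1=O
A9 | alternative 3 | 3-(2,4-difluorophenyl)-2-[4-methoxy-2-(methoxymethoxy)-5-(3-methylbut-2-enyl)phenyl]-3-oxopropanal (racemic, enolising centre) | COCOc1cc(OC)c(CC=C(C)C)cc1C(C=O)C(=O)c1ccc(F)cc1F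
A10 | alternative 3 | 1-(2,4-difluorophenyl)-2-[4-methoxy-2-(methoxymethoxy)-5-(3-methylbut-2-enyl)phenyl]ethanone | COCOc1cc(OC)c(CC=C(C)C)cc1CC(=O)c1ccc(F)cc1F
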